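## Analysis of the target

Sarmentosumin C (38) is a (2S)-5,7-dihydroxyflavanone: ring A fused to the pyranone ring C, with the phenyl ring B on C2. Ring A is fully substituted. It carries O1 at C8a, the C4 carbonyl at C4a, hydroxyls at C5 and C7, a 2-hydroxybenzyl group at C8, and at C6 a methylene that opens a linear chain of four phenol rings. Counting these rings 1 to 4 outward, the C6 methylene sits on the carbon ortho to the hydroxyl of ring 1. Every further methylene joins the carbon para to the hydroxyl of one ring to the carbon ortho to the hydroxyl of the next, and ring 4 is a plain 2-hydroxyphenyl group. C2 is the only stereocentre, an (S)-configured benzylic ether carbon β to the ketone. It has no partner to relate to, but base opens ring C to the 2'-hydroxychalcone and re-closure scrambles it, so it must be set late and kept from base. The molecule has seven phenolic hydroxyls and five diarylmethane methylenes on electron-rich rings, all open to oxidation, electrophilic substitution and quinone methide chemistry. The difficulties are the ortho/para pattern of the chain (phenol–aldehyde condensation cannot deliver it selectively), telling C6 from C8 on ring A, and the single enantiomer. The strategy rests on the chain: the carbons between rings 1/2 and 2/3 each link the position para to one phenol oxygen with the position ortho to the next. That is the connectivity an aryl 4-oxybenzoate gives when its acyl group moves from oxygen to the ortho carbon, so rings 1 to 3 can be written as a diester and the two C–C bonds made by light.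

## Retrosynthetic reasoning

**Protecting groups.** The seven phenols of 38 are taken back to methoxymethyl ethers (37); seven O–CH2 acetal bonds are cut. This acetal survives organolithiums, fluoride, Mitsunobu and palladium chemistry and leaves in dilute acid, where a flavanone keeps C2. Base or hydrogenolysis would threaten the C2–O1 bond.

**C8–CH2 bond.** 37 is cut between C8 and the salicyl methylene, giving bromoflavanone 33 and benzylic chloride 35 (used as zinc reagent 36). C8 is the last ring A carbon to be filled, and its halogen can be placed earlier without a selectivity problem. The forward coupling must be base-free so that ring C stays closed.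

**C4–C4a bond (ring C).** 33 is opened between C4 and C4a to the dibromo Weinreb amide 30. Forward, one bromine becomes lithium (31) and attacks the amide; the tetrahedral adduct 32 keeps the ketone masked until an acidic quench. The second bromine stays at C8 as the handle for the previous disconnection.

**C–Br bonds and O1–C2 bond.** 30 comes from ether 29 by double bromination, and 29 from phenol 26 and carbinol 28 (one step from ester 27). In 26 the free oxygen lies on a mirror plane through C6 and C8a, so the two open ring A carbons are equivalent and bromination cannot give isomers. Etherification with inversion turns (R)-28 into the (S) centre.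

**C6–CH2 bond.** 26 is the desilylated form of 25, which is cut into benzylic bromide 20 and silyl ether 23 (lithiated as 24). In 23 only the carbon between the two acetal oxygens can be metalated; the bulky silyl group guards the other two. 23 comes from phloroglucinol (21) through 22.

**Ring 1 handle.** 20 goes back through alcohol 19 and ester 18 to tetraphenol ester 17. The ester is the one ring 1 substituent that tolerates both light and strong acid, so it becomes an electrophile only here.

**Chain methylenes.** The methylenes between rings 1/2 and 2/3 of 17 are taken back to the ketone carbonyls of 16. Both are hydroxyl-stabilised diaryl ketones, suited to ionic hydrogenation.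

**Key disconnection.** The two aryl–carbonyl bonds of 16 (onto the ortho carbons of rings 2 and 3) are exchanged for the two ester C–O bonds of 13. Forward, each acyl group must move from oxygen to the neighbouring ortho carbon of the same molecule. The para positions are blocked and the ortho positions of each ring are equivalent, so only one product is possible.

**Assembly of the diester.** 13 is cut at the outer ester into acid 6 and phenol 12. Acid 6 comes from benzyl ester 5, and 5 from acid 3 and benzyl 4-hydroxybenzoate (4). Acid 3 comes from aldehyde 2 and methyl 5-formylsalicylate (1). Phenol 12 comes from carbinol 11, made from aldehyde 8 and bromide 9 (through Grignard reagent 10); 8 comes from salicylaldehyde (7). 8 also supplies 35 through alcohol 34.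

## Alternatives that were turned down

**Alternative 1:** Ring A is cut at C6–C7 and C4a–C8a and built from an open-chain dienolate, already carrying the chain and the cinnamoyl unit, and a malonyl-type bis-acylating agent carrying the protected salicyl group. Two C-acylations and aromatisation would give chalcone A1.
- For: every ring A substituent is placed by construction, and the 6'-methoxy group leaves only one hydroxyl able to close ring C. On the C6/C8 question this is stronger than the chosen route, which relies on mirror symmetry and a halogen handle.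
- Against: double C-acylation of a dienolate by a malonyl dihalide competes with O-acylation and ketene formation. C2 would have to come from an enantioselective, reversible oxa-Michael closure of a doubly ortho-substituted chalcone. Benzyl ethers must be hydrogenolysed next to an enone or a benzylic C2–O bond, and the 5-methyl ether needs a Lewis acid.
- Comparison: the acyclic precursor must already contain the four-ring chain, which this plan does not address. The chosen strategy makes the chain from simple benzoates and sets C2 by substitution with inversion at a purchased carbinol.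

**Alternative 2:** Ring C is cut at C4–C4a. The lithium carboxylate of an (S)-3-(2-bromoaryloxy)-3-phenylpropanoic acid undergoes bromine–lithium exchange and the aryllithium closes onto the carboxylate, giving A2, which is the same compound as 37.
- For: a known closure that fixes the ring C regiochemistry and carries a preformed stereocentre. On ring C it is as strong as the chosen route, which uses the same type of closure (on a Weinreb amide) as step 21.
- Against: as the central step it comes last, on a substrate with seven acetals, five benzylic methylenes and the C8 substituent in place, with an alkyllithium and a sluggish carboxylate electrophile. Proton transfer and elimination of the aryloxide are most costly there.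
- Comparison: it does not say how the chain is made. The chosen strategy supplies that and uses the closure as a supporting step on a smaller intermediate.

**Alternative 3:** Ring A is cut at C7–C8 and C4a–C8a and made by thermal benzannulation of a chain-bearing alkoxycyclobutenone with a salicyl-bearing siloxyalkyne (vinylketene formation, [2+2] addition, 4π opening, 6π closure), giving phenol A3.
- For: all three ring A oxygens come out differently protected and C6/C8 are fixed by the partners. On regiocontrol of ring A this is stronger than the chosen route.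
- Against: both partners are multistep. The cyclobutenone must carry the finished chain through a high-temperature pericyclic cascade. The ethyl ether needs harsh cleavage, and ring C and C2 remain to be made.
- Comparison: the chain again has to exist first, and more steps are needed. The chosen strategy gives the chain regiochemistry in one operation and reaches ring A with a two-step symmetric building block.

Key step: step 9

## Notation and assumptions

- MOM = methoxymethyl; TIPS = tri(propan-2-yl)silyl.
- "Chain benzyl" stands for the group 2-(methoxymethoxy)-5-{2-(methoxymethoxy)-5-[2-(methoxymethoxy)-5-(2-(methoxymethoxy)benzyl)benzyl]benzyl}benzyl, i.e. rings 1 to 4 as MOM ethers attached through the methylene on ring 1.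
- Assumption: compounds 4, 9 and 27 (27 in high enantiomeric purity) are purchasable; the (S) configuration of C2 rests on the (R) configuration of 27.

## Route

Step 1
Reactants: 1 methyl 5-formyl-2-hydroxybenzoate (methyl 5-formylsalicylate)
Product: 2 methyl 5-formyl-2-(methoxymethoxy)benzoate
Conditions: NaH, MOMCl, DMF, 0 °C to rt
Reagents that add atoms: chloromethyl methyl ether (MOMCl), COCCl
Why: Williamson-type acetal formation on the sodium phenoxide; capping the salicylate hydroxyl also removes a proton-transfer chromophore that would drain excitation in step 9.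

Step 2
Reactants: 2 methyl 5-formyl-2-(methoxymethoxy)benzoate
Product: 3 3-(methoxycarbonyl)-4-(methoxymethoxy)benzoic acid
Conditions: NaClO2, NaH2PO4, 2-methyl-2-butene, t-BuOH/H2O, rt
Reagents that add atoms: sodium chlorite, [Na+].[O-]Cl=O
Why: Pinnick oxidation of an aromatic aldehyde under buffered conditions that leave the MOM acetal and the methyl ester untouched; the alkene scavenges hypochlorous acid.

Step 3
Reactants: 3 3-(methoxycarbonyl)-4-(methoxymethoxy)benzoic acid; 4 benzyl 4-hydroxybenzoate
Product: 5 benzyl 4-{[3-(methoxycarbonyl)-4-(methoxymethoxy)benzoyl]oxy}benzoate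
Conditions: DCC, DMAP (cat.), CH2Cl2, 0 °C to rt
Reagents that add atoms: none
Why: Steglich esterification of a phenol; the benzyl ester keeps the ring 2 carboxyl masked and lets the chain be assembled convergently.

Step 4
Reactants: 5 benzyl 4-{[3-(methoxycarbonyl)-4-(methoxymethoxy)benzoyl]oxy}benzoate
Product: 6 4-{[3-(methoxycarbonyl)-4-(methoxymethoxy)benzoyl]oxy}benzoic acid
Conditions: H2 (1 atm), Pd/C, EtOAc, rt
Reagents that add atoms: none
Why: Hydrogenolysis of a benzyl ester; the aryl ester, methyl ester and MOM acetal are inert to neutral hydrogenation.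

Step 5
Reactants: 7 salicylaldehyde
Product: 8 2-(methoxymethoxy)benzaldehyde
Conditions: NaH, MOMCl, DMF, 0 °C to rt
Reagents that add atoms: chloromethyl methyl ether (MOMCl), COCCl
Why: MOM ether formation on the phenoxide; the aldehyde has no enolisable hydrogen and is unaffected.

Step 6
Reactants: 9 1-(benzyloxy)-4-bromobenzene; 8 2-(methoxymethoxy)benzaldehyde
Product: 11 [4-(benzyloxy)phenyl][2-(methoxymethoxy)phenyl]methanol (racemic), via arylmagnesium bromide 10 (not isolated)
Conditions: Mg, THF, reflux; then 8, 0 °C to rt; H2O/aq. NH4Cl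
Reagents that add atoms: none
Why: Grignard addition to an aromatic aldehyde; the carbinol centre is formed without control and is removed in step 7.

Step 7
Reactants: 11 [4-(benzyloxy)phenyl][2-(methoxymethoxy)phenyl]methanol
Product: 12 4-[2-(methoxymethoxy)benzyl]phenol
Conditions: H2 (1 atm), Pd/C, EtOH/EtOAc, AcOH (cat.), rt
Reagents that add atoms: none
Why: Hydrogenolysis cleaves the benzyl ether and the doubly benzylic C–OH bond in one operation, the para oxygen making the benzhydrol bond labile on palladium; the MOM acetal tolerates the trace of acetic acid.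

Step 8
Reactants: 6 4-{[3-(methoxycarbonyl)-4-(methoxymethoxy)benzoyl]oxy}benzoic acid; 12 4-[2-(methoxymethoxy)benzyl]phenol
Product: 13 4-({4-[2-(methoxymethoxy)benzyl]phenoxy}carbonyl)phenyl 3-(methoxycarbonyl)-4-(methoxymethoxy)benzoate
Conditions: DCC, DMAP (5 mol%), CH2Cl2, 0 °C
Reagents that add atoms: none
Why: Steglich esterification; low DMAP loading and low temperature keep the internal aryl ester of 6 from transacylating while the activated acid is taken up by the phenol.

Step 9
Reactants: 13 4-({4-[2-(methoxymethoxy)benzyl]phenoxy}carbonyl)phenyl 3-(methoxycarbonyl)-4-(methoxymethoxy)benzoate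
Product: 16 methyl 5-(2-hydroxy-5-{2-hydroxy-5-[2-(methoxymethoxy)benzyl]benzoyl}benzoyl)-2-(methoxymethoxy)benzoate, via ring 2 ketophenol ester 14 (not isolated), via ring 3 ketophenol ester 15 (not isolated)
Conditions: hν (254 nm, low-pressure Hg lamp), degassed MeCN (about 2 mM), FEP flow coil, 20 °C, N2
Reagents that add atoms: none
Why: Absorption at 254 nm by either aryl benzoate unit leads, from the singlet excited state, to homolysis of its ArO–C(=O) bond and to an aroyl/phenoxyl radical pair held in the solvent cage. The pair recombines at a carbon ortho to the phenoxyl oxygen and the resulting cyclohexadienone tautomerises to the 2-hydroxybenzophenone, which is the photo-Fries rearrangement of para-substituted aryl benzoates, the closest known reaction type. Either ester can react first, so 14 and 15 are both expected on the way, and a second shift in each converges on 16, whose two new aryl–carbonyl bonds stand where the target has its ring 1/ring 2 and ring 2/ring 3 methylenes. No ring is closed and no stereocentre is formed. The step needs ortho rather than para recombination and recombination inside the cage rather than between chains: the para carbon of ring 2 carries its own carbonyl group and that of ring 3 the ring 4 benzyl group, the two ortho carbons of each ring are equivalent, and the cage keeps each acyl group on its own molecule, which a Lewis-acid Fries reaction would not. The second shift must compete with the fast excited-state proton transfer of the hydroxyketone unit formed first, which is conjugated with the remaining ester and also filters the light, so high dilution, a thin irradiated layer, long exposure and re-irradiation of recovered 14 and 15 are planned; the same proton transfer should make 16 stable to the lamp. The MOM acetals, the capped salicylate ester and the diarylmethane are inert at this wavelength, and oxygen is excluded to protect the radical pairs and the benzylic methylene.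

Step 10
Reactants: 16 methyl 5-(2-hydroxy-5-{2-hydroxy-5-[2-(methoxymethoxy)benzyl]benzoyl}benzoyl)-2-(methoxymethoxy)benzoate
Product: 17 methyl 2-hydroxy-5-{2-hydroxy-5-[2-hydroxy-5-(2-hydroxybenzyl)benzyl]benzyl}benzoate
Conditions: Et3SiH (10 equiv), TFA/CH2Cl2 (1:1), 0 °C to rt
Reagents that add atoms: none
Why: Ionic hydrogenation: each protonated diaryl ketone gives a benzhydryl cation stabilised by ortho and para hydroxyls and is reduced to the methylene by the silane. The acid removes both MOM acetals, which is accepted, and the silane reduces the freed methoxymethyl cation so that it cannot alkylate the phenols; the methyl salicylate ester is inert.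

Step 11
Reactants: 17 methyl 2-hydroxy-5-{2-hydroxy-5-[2-hydroxy-5-(2-hydroxybenzyl)benzyl]benzyl}benzoate
Product: 18 methyl 2-(methoxymethoxy)-5-{2-(methoxymethoxy)-5-[2-(methoxymethoxy)-5-(2-(methoxymethoxy)benzyl)benzyl]benzyl}benzoate
Conditions: NaH (5 equiv), MOMCl (5 equiv), DMF, 0 °C to rt
Reagents that add atoms: chloromethyl methyl ether (MOMCl), COCCl
Why: Exhaustive O-alkylation of four phenoxides; NaH deprotonates the chelated salicylate hydroxyl as well, so one protecting group serves all four rings.

Step 12
Reactants: 18 methyl 2-(methoxymethoxy)-5-{2-(methoxymethoxy)-5-[2-(methoxymethoxy)-5-(2-(methoxymethoxy)benzyl)benzyl]benzyl}benzoate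
Product: 19 [2-(methoxymethoxy)-5-{2-(methoxymethoxy)-5-[2-(methoxymethoxy)-5-(2-(methoxymethoxy)benzyl)benzyl]benzyl}phenyl]methanol (chain benzyl alcohol)
Conditions: LiAlH4, THF, 0 °C; aq. NaOH work-up
Reagents that add atoms: none
Why: Hydride reduction of an aryl ester to the benzylic alcohol; acetals and diarylmethanes are inert.

Step 13
Reactants: 19 chain benzyl alcohol
Product: 20 chain benzyl bromide, 2-(bromomethyl)-1-(methoxymethoxy)-4-{2-(methoxymethoxy)-5-[2-(methoxymethoxy)-5-(2-(methoxymethoxy)benzyl)benzyl]benzyl}benzene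
Conditions: CBr4, PPh3, CH2Cl2, 0 °C; used at once
Reagents that add atoms: carbon tetrabromide, BrC(Br)(Br)Br
Why: Appel bromination under neutral conditions that spare the acetals; the reactive ortho-alkoxybenzyl bromide is not stored.

Step 14
Reactants: 21 phloroglucinol
Product: 22 3,5-bis(methoxymethoxy)phenol
Conditions: NaH (2.0 equiv), MOMCl (2.0 equiv), DMF, 0 °C; chromatography
Reagents that add atoms: chloromethyl methyl ether (MOMCl), COCCl
Why: Partial O-alkylation of three equivalent hydroxyls, so only the degree of alkylation has to be controlled; with two equivalents the bis-ether should be the main component and is separated from mono- and tris-ethers.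

Step 15
Reactants: 22 3,5-bis(methoxymethoxy)phenol
Product: 23 [3,5-bis(methoxymethoxy)phenoxy]tri(propan-2-yl)silane
Conditions: TIPSCl, imidazole, DMF, rt
Reagents that add atoms: chlorotri(propan-2-yl)silane (TIPSCl), CC(C)[Si](Cl)(C(C)C)C(C)C
Why: Silylation of the phenol; the bulky silyl ether shields both of its ortho carbons from lithiation and is later removed by fluoride without touching the acetals.

Step 16
Reactants: 23 [3,5-bis(methoxymethoxy)phenoxy]tri(propan-2-yl)silane; 20 chain benzyl bromide
Product: 25 {4-(chain benzyl)-3,5-bis(methoxymethoxy)phenoxy}tri(propan-2-yl)silane, via aryllithium 24 (not isolated)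
Conditions: 23 (1.5 equiv), n-BuLi, THF, 0 °C; CuI (10 mol%); then 20, −78 °C to rt
Reagents that add atoms: none
Why: Directed ortho-metalation at the only carbon flanked by two chelating MOM oxygens, then alkylation of the aryllithium by the benzylic bromide; copper catalysis and an excess of the cheap nucleophile suppress halogen–metal exchange and homocoupling. This forms the C6–CH2 bond.

Step 17
Reactants: 25 {4-(chain benzyl)-3,5-bis(methoxymethoxy)phenoxy}tri(propan-2-yl)silane
Product: 26 4-(chain benzyl)-3,5-bis(methoxymethoxy)phenol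
Conditions: TBAF, AcOH (1:1), THF, 0 °C to rt
Reagents that add atoms: none
Why: Fluoride cleavage of the aryl silyl ether, buffered so that the electron-rich phenoxide is not left exposed to air; it frees the one oxygen on the mirror plane of ring A.

Step 18
Reactants: 27 ethyl (R)-3-hydroxy-3-phenylpropanoate
Product: 28 (R)-3-hydroxy-N-methoxy-N-methyl-3-phenylpropanamide
Conditions: MeNHOMe·HCl, i-PrMgCl, THF, −20 to 0 °C
Reagents that add atoms: N,O-dimethylhydroxylamine hydrochloride, CNOC.Cl
Why: Aminolysis of the ester by the chloromagnesium amide (Weinreb amide formation); the carbinol centre is not involved and keeps its configuration.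

Step 19
Reactants: 26 4-(chain benzyl)-3,5-bis(methoxymethoxy)phenol; 28 (R)-3-hydroxy-N-methoxy-N-methyl-3-phenylpropanamide
Product: 29 (3S)-3-[4-(chain benzyl)-3,5-bis(methoxymethoxy)phenoxy]-N-methoxy-N-methyl-3-phenylpropanamide
Conditions: PPh3, DIAD, toluene, 0 °C to rt
Reagents that add atoms: none
Why: Mitsunobu etherification: the phenoxide displaces the oxyphosphonium group by SN2 with inversion, so the (R)-carbinol gives the (S)-ether that becomes C2. The amide acidifies the α-hydrogens less than an ester would, which disfavours elimination to the cinnamoyl compound.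

Step 20
Reactants: 29 (3S)-3-[4-(chain benzyl)-3,5-bis(methoxymethoxy)phenoxy]-N-methoxy-N-methyl-3-phenylpropanamide
Product: 30 (3S)-3-[2,6-dibromo-4-(chain benzyl)-3,5-bis(methoxymethoxy)phenoxy]-N-methoxy-N-methyl-3-phenylpropanamide
Conditions: NBS (2.05 equiv), CH2Cl2, −40 to 0 °C, dark
Reagents that add atoms: N-bromosuccinimide, O=C1CCC(=O)N1Br
Why: Electrophilic aromatic bromination; the trioxygenated ring A is far more reactive than the mono-oxygenated chain rings, and its two open carbons are equivalent, so both are brominated without isomers. One bromine serves ring closure, the other the C8 coupling.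

Step 21
Reactants: 30 (3S)-3-[2,6-dibromo-4-(chain benzyl)-3,5-bis(methoxymethoxy)phenoxy]-N-methoxy-N-methyl-3-phenylpropanamide
Product: 33 (2S)-8-bromo-6-(chain benzyl)-5,7-bis(methoxymethoxy)-2-phenylchroman-4-one, via aryllithium 31 (not isolated), via tetrahedral adduct 32 (not isolated)
Conditions: n-BuLi (1.05 equiv), THF, −78 °C; AcOH/THF at −78 °C, then aq. work-up
Reagents that add atoms: none
Why: Parham cyclisation: bromine–lithium exchange at −78 °C outruns addition of butyllithium to the amide, and the aryllithium adds to the Weinreb amide in a 6-exo-trig closure. The chelated adduct keeps the ketone masked until the acidic quench, so C2 never meets an enolate or a free phenoxide; either bromine leads to the same product and the other remains at C8.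

Step 22
Reactants: 8 2-(methoxymethoxy)benzaldehyde
Product: 34 [2-(methoxymethoxy)phenyl]methanol
Conditions: NaBH4, MeOH, 0 °C
Reagents that add atoms: none
Why: Borohydride reduction of an aromatic aldehyde.

Step 23
Reactants: 34 [2-(methoxymethoxy)phenyl]methanol
Product: 35 1-(chloromethyl)-2-(methoxymethoxy)benzene
Conditions: NCS, PPh3, THF, 0 °C to rt
Reagents that add atoms: N-chlorosuccinimide, O=C1CCC(=O)N1Cl
Why: Appel-type chlorination through the chlorophosphonium salt, neutral and compatible with the acetal; the chloride is the better partner for zinc insertion.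

Step 24
Reactants: 35 1-(chloromethyl)-2-(methoxymethoxy)benzene; 33 (2S)-8-bromo-6-(chain benzyl)-5,7-bis(methoxymethoxy)-2-phenylchroman-4-one
Product: 37 (2S)-6-(chain benzyl)-5,7-bis(methoxymethoxy)-8-[2-(methoxymethoxy)benzyl]-2-phenylchroman-4-one, via benzylzinc chloride 36 (not isolated)
Conditions: 35, Zn dust, LiCl, THF, rt; then 33, Pd(OAc)2 (5 mol%), SPhos (10 mol%), THF, 50 °C
Reagents that add atoms: none
Why: Negishi coupling of a benzylic zinc reagent with a hindered, electron-rich aryl bromide, for which a bulky biarylphosphine is suited. No base is present, so the flavanone cannot open to the chalcone and C2 is kept.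

Step 25
Reactants: 37 (2S)-6-(chain benzyl)-5,7-bis(methoxymethoxy)-8-[2-(methoxymethoxy)benzyl]-2-phenylchroman-4-one
Product: 38 sarmentosumin C, (2S)-5,7-dihydroxy-8-(2-hydroxybenzyl)-6-{2-hydroxy-5-[2-hydroxy-5-(2-hydroxy-5-(2-hydroxybenzyl)benzyl)benzyl]benzyl}-2-phenylchroman-4-one
Conditions: HCl (3 M aq.), MeOH/THF, 45 °C
Reagents that add atoms: none
Why: Acid-catalysed acetal exchange removes all seven MOM groups, methanol trapping the methoxymethyl cation as dimethoxymethane before it can attack the phenol rings; a 5-hydroxyflavanone is stable to dilute acid, so C2 is not touched.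

## Compound list

1 | methyl 5-formyl-2-hydroxybenzoate | COC(=O)c1cc(C=O)ccc1O | starting material
2 | methyl 5-formyl-2-(methoxymethoxy)benzoate | COCOc1ccc(C=O)cc1C(=O)OC | intermediate
3 | 3-(methoxycarbonyl)-4-(methoxymethoxy)benzoic acid | COCOc1ccc(cc1C(=O)OC)C(=O)O | intermediate
4 | benzyl 4-hydroxybenzoate | O=C(OCc1ccccc1)c1ccc(O)cc1 | starting material
5 | benzyl 4-{[3-(methoxycarbonyl)-4-(methoxymethoxy)benzoyl]oxy}benzoate | COCOc1ccc(cc1C(=O)OC)C(=O)Oc1ccc(cc1)C(=O)OCc1ccccc1 | intermediate
6 | 4-{[3-(methoxycarbonyl)-4-(methoxymethoxy)benzoyl]oxy}benzoic acid | COCOc1ccc(cc1C(=O)OC)C(=O)Oc1ccc(cc1)C(=O)O | intermediate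
7 | salicylaldehyde (2-hydroxybenzaldehyde) | O=Cc1ccccc1O | starting material
8 | 2-(methoxymethoxy)benzaldehyde | COCOc1ccccc1C=O | intermediate
9 | 1-(benzyloxy)-4-bromobenzene | Brc1ccc(OCc2ccccc2)cc1 | starting material
10 | [4-(benzyloxy)phenyl]magnesium bromide (not isolated) | Br[Mg]c1ccc(OCc2ccccc2)cc1 | intermediate
11 | [4-(benzyloxy)phenyl][2-(methoxymethoxy)phenyl]methanol (racemic) | COCOc1ccccc1C(O)c1ccc(OCc2ccccc2)cc1 | intermediate
12 | 4-[2-(methoxymethoxy)benzyl]phenol | COCOc1ccccc1Cc1ccc(O)cc1 | intermediate
13 | 4-({4-[2-(methoxymethoxy)benzyl]phenoxy}carbonyl)phenyl 3-(methoxycarbonyl)-4-(methoxymethoxy)benzoate | COCOc1ccc(cc1C(=O)OC)C(=O)Oc1ccc(cc1)C(=O)Oc1ccc(Cc2ccccc2OCOC)cc1 | intermediate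
14 | 4-[2-(methoxymethoxy)benzyl]phenyl 4-hydroxy-3-[3-(methoxycarbonyl)-4-(methoxymethoxy)benzoyl]benzoate (not isolated) | COCOc1ccc(cc1C(=O)OC)C(=O)c1cc(ccc1O)C(=O)Oc1ccc(Cc2ccccc2OCOC)cc1 | intermediate
15 | 4-{2-hydroxy-5-[2-(methoxymethoxy)benzyl]benzoyl}phenyl 3-(methoxycarbonyl)-4-(methoxymethoxy)benzoate (not isolated) | COCOc1ccc(cc1C(=O)OC)C(=O)Oc1ccc(cc1)C(=O)c1cc(Cc2ccccc2OCOC)ccc1O | intermediate
16 | methyl 5-(2-hydroxy-5-{2-hydroxy-5-[2-(methoxymethoxy)benzyl]benzoyl}benzoyl)-2-(methoxymethoxy)benzoate | COCOc1ccc(cc1C(=O)OC)C(=O)c1cc(ccc1O)C(=O)c1cc(Cc2ccccc2OCOC)ccc1O | intermediate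
17 | methyl 2-hydroxy-5-{2-hydroxy-5-[2-hydroxy-5-(2-hydroxybenzyl)benzyl]benzyl}benzoate | COC(=O)c1cc(Cc2cc(Cc3cc(Cc4ccccc4O)ccc3O)ccc2O)ccc1O | intermediate
18 | methyl 2-(methoxymethoxy)-5-{2-(methoxymethoxy)-5-[2-(methoxymethoxy)-5-(2-(methoxymethoxy)benzyl)benzyl]benzyl}benzoate | COC(=O)c1cc(Cc2cc(Cc3cc(Cc4ccccc4OCOC)ccc3OCOC)ccc2OCOC)ccc1OCOC | intermediate
19 | [2-(methoxymethoxy)-5-{2-(methoxymethoxy)-5-[2-(methoxymethoxy)-5-(2-(methoxymethoxy)benzyl)benzyl]benzyl}phenyl]methanol | OCc1cc(Cc2cc(Cc3cc(Cc4ccccc4OCOC)ccc3OCOC)ccc2OCOC)ccc1OCOC | intermediate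
20 | 2-(bromomethyl)-1-(methoxymethoxy)-4-{2-(methoxymethoxy)-5-[2-(methoxymethoxy)-5-(2-(methoxymethoxy)benzyl)benzyl]benzyl}benzene | BrCc1cc(Cc2cc(Cc3cc(Cc4ccccc4OCOC)ccc3OCOC)ccc2OCOC)ccc1OCOC | intermediate
21 | phloroglucinol (benzene-1,3,5-triol) | Oc1cc(O)cc(O)c1 | starting material
22 | 3,5-bis(methoxymethoxy)phenol | COCOc1cc(O)cc(OCOC)c1 | intermediate
23 | [3,5-bis(methoxymethoxy)phenoxy]tri(propan-2-yl)silane | COCOc1cc(O[Si](C(C)C)(C(C)C)C(C)C)cc(OCOC)c1 | intermediate
24 | {2,6-bis(methoxymethoxy)-4-[tri(propan-2-yl)silyloxy]phenyl}lithium (not isolated) | [Li]c1c(OCOC)cc(O[Si](C(C)C)(C(C)C)C(C)C)cc1OCOC | intermediate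
25 | {4-(chain benzyl)-3,5-bis(methoxymethoxy)phenoxy}tri(propan-2-yl)silane | CC(C)[Si](C(C)C)(C(C)C)Oc1cc(OCOC)c(Cc2cc(Cc3cc(Cc4cc(Cc5ccccc5OCOC)ccc4OCOC)ccc3OCOC)ccc2OCOC)c(OCOC)c1 | intermediate
26 | 4-(chain benzyl)-3,5-bis(methoxymethoxy)phenol | Oc1cc(OCOC)c(Cc2cc(Cc3cc(Cc4cc(Cc5ccccc5OCOC)ccc4OCOC)ccc3OCOC)ccc2OCOC)c(OCOC)c1 | intermediate
27 | ethyl (R)-3-hydroxy-3-phenylpropanoate | CCOC(=O)C[C@@H](O)c1ccccc1 | starting material
28 | (R)-3-hydroxy-N-methoxy-N-methyl-3-phenylpropanamide | CON(C)C(=O)C[C@@H](O)c1ccccc1 | intermediate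
29 | (3S)-3-[4-(chain benzyl)-3,5-bis(methoxymethoxy)phenoxy]-N-methoxy-N-methyl-3-phenylpropanamide | CON(C)C(=O)C[C@@H](c1ccccc1)Oc1cc(OCOC)c(Cc2cc(Cc3cc(Cc4cc(Cc5ccccc5OCOC)ccc4OCOC)ccc3OCOC)ccc2OCOC)c(OCOC)c1 | intermediate
30 | (3S)-3-[2,6-dibromo-4-(chain benzyl)-3,5-bis(methoxymethoxy)phenoxy]-N-methoxy-N-methyl-3-phenylpropanamide | CON(C)C(=O)C[C@@H](c1ccccc1)Oc1c(Br)c(OCOC)c(Cc2cc(Cc3cc(Cc4cc(Cc5ccccc5OCOC)ccc4OCOC)ccc3OCOC)ccc2OCOC)c(OCOC)c1Br | intermediate
31 | aryllithium from 30 by exchange of one bromine, (3S) (not isolated) | CON(C)C(=O)C[C@@H](c1ccccc1)Oc1c(Br)c(OCOC)c(Cc2cc(Cc3cc(Cc4cc(Cc5ccccc5OCOC)ccc4OCOC)ccc3OCOC)ccc2OCOC)c(OCOC)c1[Li] | intermediate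
32 | lithium (2S)-8-bromo-6-(chain benzyl)-4-[methoxy(methyl)amino]-5,7-bis(methoxymethoxy)-2-phenylchroman-4-olate, C4 undefined (not isolated) | CON(C)C1(O[Li])C[C@@H](c2ccccc2)Oc2c(Br)c(OCOC)c(Cc3cc(Cc4cc(Cc5cc(Cc6ccccc6OCOC)ccc5OCOC)ccc4OCOC)ccc3OCOC)c(OCOC)c21 | intermediate
33 | (2S)-8-bromo-6-(chain benzyl)-5,7-bis(methoxymethoxy)-2-phenylchroman-4-one | O=C1C[C@@H](c2ccccc2)Oc2c(Br)c(OCOC)c(Cc3cc(Cc4cc(Cc5cc(Cc6ccccc6OCOC)ccc5OCOC)ccc4OCOC)ccc3OCOC)c(OCOC)c21 | intermediate
34 | [2-(methoxymethoxy)phenyl]methanol | COCOc1ccccc1CO | intermediate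
35 | 1-(chloromethyl)-2-(methoxymethoxy)benzene | COCOc1ccccc1CCl | intermediate
36 | [2-(methoxymethoxy)benzyl]zinc chloride (not isolated) | COCOc1ccccc1C[Zn]Cl | intermediate
37 | (2S)-6-(chain benzyl)-5,7-bis(methoxymethoxy)-8-[2-(methoxymethoxy)benzyl]-2-phenylchroman-4-one | O=C1C[C@@H](c2ccccc2)Oc2c(Cc3ccccc3OCOC)c(OCOC)c(Cc3cc(Cc4cc(Cc5cc(Cc6ccccc6OCOC)ccc5OCOC)ccc4OCOC)ccc3OCOC)c(OCOC)c21 | intermediate
38 | sarmentosumin C, (2S)-5,7-dihydroxy-8-(2-hydroxybenzyl)-6-{2-hydroxy-5-[2-hydroxy-5-(2-hydroxy-5-(2-hydroxybenzyl)benzyl)benzyl]benzyl}-2-phenylchroman-4-one | O=C1C[C@@H](c2ccccc2)Oc2c(Cc3ccccc3O)c(O)c(Cc3cc(Cc4cc(Cc5cc(Cc6ccccc6O)ccc5O)ccc4O)ccc3O)c(O)c21 | target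

## Step count and least certain steps

Total step count: 25. Longest linear sequence: 17 steps (steps 1, 2, 3, 4, 8, 9, 10, 11, 12, 13, 16, 17, 19, 20, 21, 24, 25).

**Step 9 (key step).** The most likely failure is stalling after one acyl shift. The hydroxyketone unit formed first is conjugated with the remaining ester, returns the excitation to the ground state by proton transfer and filters the light, while slow turnover gives cage escape more chances to cleave the esters into phenols and acyl fragments. The fallback replaces the photochemical shifts by aryllithium additions; it sets out from phenol 12 and aldehyde 2 and comes back at tetraphenol ester 17. Ortho-bromination of 12 (NBS, catalytic i-Pr2NH, CH2Cl2, 0 °C) gives 2-bromo-4-[2-(methoxymethoxy)benzyl]phenol F1, which is capped (NaH, MOMCl) as 2-bromo-1-(methoxymethoxy)-4-[2-(methoxymethoxy)benzyl]benzene F2. Commercial 3-bromo-4-hydroxybenzaldehyde is protected in the same way as 3-bromo-4-(methoxymethoxy)benzaldehyde F3. Bromine–lithium exchange on F2 (n-BuLi, THF, −78 °C) and addition to F3 should give [3-bromo-4-(methoxymethoxy)phenyl]{2-(methoxymethoxy)-5-[2-(methoxymethoxy)benzyl]phenyl}methanol F4. Deprotonation of its hydroxyl and a second exchange (2 equiv n-BuLi), then addition to aldehyde 2, whose formyl group reacts before the methyl ester at −78 °C, should give methyl 5-{hydroxy[5-(hydroxy{2-(methoxymethoxy)-5-[2-(methoxymethoxy)benzyl]phenyl}methyl)-2-(methoxymethoxy)phenyl]methyl}-2-(methoxymethoxy)benzoate F5. Ionic hydrogenation of F5 (Et3SiH, TFA) removes both carbinol hydroxyls and all four MOM groups and gives 17.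

**Step 21 (ring closure).** Three processes can take the aryllithium off course: proton transfer from the α-methylene of the amide followed by β-elimination of the aryloxide, a second bromine–lithium exchange that removes the C8 bromine, and direct addition of butyllithium to the amide. The fallback closes ring C electrophilically; it sets out from phenol 26 and ester 27 and comes back at bromoflavanone 33. Mitsunobu etherification of 26 with 27 gives ethyl (3S)-3-[4-(chain benzyl)-3,5-bis(methoxymethoxy)phenoxy]-3-phenylpropanoate F11. Saponification (LiOH, THF/H2O, 0 °C) gives the acid F10 described under step 19. Activation as the mixed anhydride (TFAA, CH2Cl2, 0 °C) lets the trioxygenated ring A acylate itself at either of its two equivalent open carbons (intramolecular Friedel–Crafts acylation) to give (2S)-6-(chain benzyl)-5,7-bis(methoxymethoxy)-2-phenylchroman-4-one F12. Bromination of the one remaining ring A carbon (NBS, MeCN, 0 °C) gives 33.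

**Step 19 (etherification, sets C2).** The activated β-hydroxy amide may eliminate to the cinnamamide, and the benzylic oxyphosphonium ion may partly ionise, which would erode the enantiomeric purity. The fallback uses a carbinol that cannot eliminate to a conjugated carbonyl compound; it sets out from phenol 26 and comes back at amide 29. Mitsunobu etherification of 26 with commercial (R)-1-phenylbut-3-en-1-ol gives 5-{[(1S)-1-phenylbut-3-en-1-yl]oxy}-2-(chain benzyl)-1,3-bis(methoxymethoxy)benzene F8. Lemieux–Johnson cleavage (OsO4 cat., NaIO4, 2,6-lutidine, dioxane/H2O) gives (3S)-3-[4-(chain benzyl)-3,5-bis(methoxymethoxy)phenoxy]-3-phenylpropanal F9, which is oxidised at once (NaClO2, NaH2PO4, 2-methyl-2-butene) to (3S)-3-[4-(chain benzyl)-3,5-bis(methoxymethoxy)phenoxy]-3-phenylpropanoic acid F10. Coupling with N,O-dimethylhydroxylamine (EDC, HOBt, i-Pr2NEt) gives 29.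

**Step 16 (union of chain and ring A).** Halogen–metal exchange between the aryllithium and the benzylic bromide would lead to homocoupling, and the ortho-alkoxybenzyl bromide may ionise or cyclise before it couples. The fallback uses carbonyl addition; it sets out from alcohol 19 and comes back at silyl ether 25. Oxidation of 19 (MnO2, CH2Cl2) gives 2-(methoxymethoxy)-5-{2-(methoxymethoxy)-5-[2-(methoxymethoxy)-5-(2-(methoxymethoxy)benzyl)benzyl]benzyl}benzaldehyde F6. Addition of aryllithium 24 (THF, −78 °C) gives {2,6-bis(methoxymethoxy)-4-[tri(propan-2-yl)silyloxy]phenyl}[2-(methoxymethoxy)-5-{2-(methoxymethoxy)-5-[2-(methoxymethoxy)-5-(2-(methoxymethoxy)benzyl)benzyl]benzyl}phenyl]methanol F7. Hydrogenolysis of its doubly benzylic hydroxyl, made labile by three ortho oxygens (H2, Pd(OH)2/C, EtOAc), gives 25.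

## Further compounds

F1 | step 9 | 2-bromo-4-[2-(methoxymethoxy)benzyl]phenol | COCOc1ccccc1Cc1ccc(O)c(Br)c1
F2 | step 9 | 2-bromo-1-(methoxymethoxy)-4-[2-(methoxymethoxy)benzyl]benzene | COCOc1ccccc1Cc1ccc(OCOC)c(Br)c1
F3 | step 9 | 3-bromo-4-(methoxymethoxy)benzaldehyde | COCOc1ccc(C=O)cc1Br
F4 | step 9 | [3-bromo-4-(methoxymethoxy)phenyl]{2-(methoxymethoxy)-5-[2-(methoxymethoxy)benzyl]phenyl}methanol | COCOc1ccccc1Cc1ccc(OCOC)c(c1)C(O)c1ccc(OCOC)c(Br)c1
F5 | step 9 | methyl 5-{hydroxy[5-(hydroxy{2-(methoxymethoxy)-5-[2-(methoxymethoxy)benzyl]phenyl}methyl)-2-(methoxymethoxy)phenyl]methyl}-2-(methoxymethoxy)benzoate | COCOc1ccccc1Cc1ccc(OCOC)c(c1)C(O)c1ccc(OCOC)c(c1)C(O)c1ccc(OCOC)c(c1)C(=O)OC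
F6 | step 16 | 2-(methoxymethoxy)-5-{2-(methoxymethoxy)-5-[2-(methoxymethoxy)-5-(2-(methoxymethoxy)benzyl)benzyl]benzyl}benzaldehyde | O=Cc1cc(Cc2cc(Cc3cc(Cc4ccccc4OCOC)ccc3OCOC)ccc2OCOC)ccc1OCOC
F7 | step 16 | {2,6-bis(methoxymethoxy)-4-[tri(propan-2-yl)silyloxy]phenyl}[2-(methoxymethoxy)-5-{2-(methoxymethoxy)-5-[2-(methoxymethoxy)-5-(2-(methoxymethoxy)benzyl)benzyl]benzyl}phenyl]methanol | CC(C)[Si](C(C)C)(C(C)C)Oc1cc(OCOC)c(C(O)c2cc(Cc3cc(Cc4cc(Cc5ccccc5OCOC)ccc4OCOC)ccc3OCOC)ccc2OCOC)c(OCOC)c1
F8 | step 19 | 5-{[(1S)-1-phenylbut-3-en-1-yl]oxy}-2-(chain benzyl)-1,3-bis(methoxymethoxy)benzene | C=CC[C@@H](c1ccccc1)Oc1cc(OCOC)c(Cc2cc(Cc3cc(Cc4cc(Cc5ccccc5OCOC)ccc4OCOC)ccc3OCOC)ccc2OCOC)c(OCOC)c1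
F9 | step 19 | (3S)-3-[4-(chain benzyl)-3,5-bis(methoxymethoxy)phenoxy]-3-phenylpropanal | O=CC[C@@H](c1ccccc1)Oc1cc(OCOC)c(Cc2cc(Cc3cc(Cc4cc(Cc5ccccc5OCOC)ccc4OCOC)ccc3OCOC)ccc2OCOC)c(OCOC)c1
F10 | step 19 | (3S)-3-[4-(chain benzyl)-3,5-bis(methoxymethoxy)phenoxy]-3-phenylpropanoic acid | OC(=O)C[C@@H](c1ccccc1)Oc1cc(OCOC)c(Cc2cc(Cc3cc(Cc4cc(Cc5ccccc5OCOC)ccc4OCOC)ccc3OCOC)ccc2OCOC)c(OCOC)c1
F11 | step 21 | ethyl (3S)-3-[4-(chain benzyl)-3,5-bis(methoxymethoxy)phenoxy]-3-phenylpropanoate | CCOC(=O)C[C@@H](c1ccccc1)Oc1cc(OCOC)c(Cc2cc(Cc3cc(Cc4cc(Cc5ccccc5OCOC)ccc4OCOC)ccc3OCOC)ccc2OCOC)c(OCOC)c1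
F12 | step 21 | (2S)-6-(chain benzyl)-5,7-bis(methoxymethoxy)-2-phenylchroman-4-one | O=C1C[C@@H](c2ccccc2)Oc2cc(OCOC)c(Cc3cc(Cc4cc(Cc5cc(Cc6ccccc6OCOC)ccc5OCOC)ccc4OCOC)ccc3OCOC)c(OCOC)c21
A1 | alternative 1 | (E)-2',4'-dihydroxy-6'-methoxy-3'-[2-(benzyloxy)benzyl]-5'-(tetra-O-benzyl chain methyl)chalcone | COc1c(C(=O)/C=C/c2ccccc2)c(O)c(Cc2ccccc2OCc2ccccc2)c(O)c1Cc1cc(Cc2cc(Cc3cc(Cc4ccccc4OCc4ccccc4)ccc3OCc3ccccc3)ccc2OCc2ccccc2)ccc1OCc1ccccc1
A2 | alternative 2 | hepta(methoxymethyl) ether of (S)-sarmentosumin C | O=C1C[C@@H](c2ccccc2)Oc2c(Cc3ccccc3OCOC)c(OCOC)c(Cc3cc(Cc4cc(Cc5cc(Cc6ccccc6OCOC)ccc5OCOC)ccc4OCOC)ccc3OCOC)c(OCOC)c21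
A3 | alternative 3 | 2-(chain methyl)-3-ethoxy-6-[2-(methoxymethoxy)benzyl]-5-(triisopropylsiloxy)phenol | CCOc1cc(O[Si](C(C)C)(C(C)C)C(C)C)c(Cc2ccccc2OCOC)c(O)c1Cc1cc(Cc2cc(Cc3cc(Cc4ccccc4OCOC)ccc3OCOC)ccc2OCOC)ccc1OCOC
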